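**Strategy**

Ring C of the flavonol is cut at C4a–C4, C4–C3 and O1–C2. The C4 carbonyl lies between ring A carbon C4a and C3, and the ring A oxygen O1 on C8a, ortho to C4a, is bonded to the aryl-bearing C2, so ring C maps onto an ortho-iodophenol, carbon monoxide and an arylacetylene. One palladium-catalysed carbonylative alkyne annulation should join the three and close ring C as the flavone. The iodophenol carries the C7 methoxy group, a methoxymethyl ether on the C8 oxygen and a benzyl ether on the C5 oxygen, matching the 4′-benzyl ether of the alkyne; acetate exchange at C8, C3 hydroxylation and one hydrogenolysis follow.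

Key step: step 8

Remark: the C5 oxygen is carried as a benzyl ether instead of a methyl ether, a protecting-group choice that lets the C5 and 4′ oxygens be freed together by a final hydrogenolysis and keeps Lewis acids away from the C8 acetate; epoxide 18 is racemic, which is of no consequence because both of its stereocentres are lost in the same step.

**Route**

Step 1
Reactants: 1 2,4-dihydroxy-6-methoxybenzaldehyde
Product: 2 4-(benzyloxy)-2-hydroxy-6-methoxybenzaldehyde
Conditions: BnBr (1.05 equiv), NaHCO3, MeCN, 70 °C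
Reagents that add atoms: benzyl bromide, BrCc1ccccc1
Why: Williamson etherification should take place only at the 4-hydroxyl, because the 2-hydroxyl is held in a hydrogen bond to the aldehyde and is too weakly acidic to be alkylated under bicarbonate.

Step 2
Reactants: 2 4-(benzyloxy)-2-hydroxy-6-methoxybenzaldehyde
Product: 3 5-(benzyloxy)-2-formyl-3-methoxyphenyl diethylcarbamate
Conditions: Et2NCOCl, K2CO3, MeCN, reflux
Reagents that add atoms: diethylcarbamoyl chloride, CCN(CC)C(Cl)=O
Why: O-Carbamoylation (nucleophilic acyl substitution by the phenoxide) under the stronger carbonate base caps the chelated phenol with the group that later directs the lithiation.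

Step 3
Reactants: 3 5-(benzyloxy)-2-formyl-3-methoxyphenyl diethylcarbamate
Product: 5 5-(benzyloxy)-2-hydroxy-3-methoxyphenyl diethylcarbamate, via aryl formate 4 (not isolated)
Conditions: mCPBA, CH2Cl2, 0 °C → rt; aq Na2S2O3 wash; then K2CO3 (cat.), MeOH, 0 °C
Reagents that add atoms: 3-chloroperbenzoic acid (mCPBA), O=C(OO)c1cccc(Cl)c1
Why: Baeyer–Villiger oxidation of the aldehyde (Dakin-type) should proceed with migration of the electron-rich aryl group, which bears ortho-methoxy and para-benzyloxy donors, and the aryl formate is methanolysed under conditions far too mild to cleave or shift the diethylcarbamate.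

Step 4
Reactants: 5 5-(benzyloxy)-2-hydroxy-3-methoxyphenyl diethylcarbamate
Product: 6 5-(benzyloxy)-3-methoxy-2-(methoxymethoxy)phenyl diethylcarbamate
Conditions: MOMCl, i-Pr2NEt, CH2Cl2, 0 °C → rt
Reagents that add atoms: chloromethyl methyl ether, COCCl
Why: O-Alkylation of the phenol with the α-chloro ether (acetal formation) under a hindered amine base gives the base-stable MOM ether without generating a long-lived phenoxide next to the carbamate.

Step 5
Reactants: 6 5-(benzyloxy)-3-methoxy-2-(methoxymethoxy)phenyl diethylcarbamate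
Product: 8 3-(benzyloxy)-2-iodo-5-methoxy-6-(methoxymethoxy)phenyl diethylcarbamate, via aryllithium 7 (not isolated)
Conditions: s-BuLi, TMEDA, THF, −78 °C; then I2 in THF, −78 °C
Reagents that add atoms: iodine, II
Why: Directed ortho-metalation: the O-carbamate is the strongest director present and its only free ortho position is further acidified by the flanking benzyloxy group, so lithiation should occur there alone, and the iodine quench at −78 °C precedes any anionic ortho-Fries rearrangement.

Step 6
Reactants: 8 3-(benzyloxy)-2-iodo-5-methoxy-6-(methoxymethoxy)phenyl diethylcarbamate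
Product: 9 3-(benzyloxy)-2-iodo-5-methoxy-6-(methoxymethoxy)phenol
Conditions: NaOH, EtOH–H2O, reflux, argon; then aq NH4Cl
Reagents that add atoms: none
Why: Alkaline hydrolysis of the aryl carbamate (acyl substitution at the carbamoyl carbon with loss of the aryloxide) frees the phenol, while the ethers, the MOM acetal and the aryl iodide are inert to hydroxide and the buffered work-up spares the acetal.

Step 7
Reactants: 10 4-(benzyloxy)benzaldehyde
Product: 11 1-(benzyloxy)-4-ethynylbenzene
Conditions: dimethyl (1-diazo-2-oxopropyl)phosphonate, K2CO3, MeOH, rt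
Reagents that add atoms: dimethyl (1-diazo-2-oxopropyl)phosphonate, COP(=O)(OC)C(=[N+]=[N-])C(C)=O
Why: Ohira–Bestmann homologation: methanolysis of the reagent gives the diazomethylphosphonate anion, which olefinates the aldehyde, and loss of N2 with a 1,2-hydrogen shift gives the terminal alkyne under conditions that do not touch the benzyl ether.

Step 8
Reactants: 9 3-(benzyloxy)-2-iodo-5-methoxy-6-(methoxymethoxy)phenol; 11 1-(benzyloxy)-4-ethynylbenzene; 12 carbon monoxide
Product: 15 5-(benzyloxy)-2-[4-(benzyloxy)phenyl]-7-methoxy-8-(methoxymethoxy)-4H-chromen-4-one, via ortho-hydroxyaryl ynone 13 (not isolated), via enaminone 14 (not isolated)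
Conditions: PdCl2(dppf) (5 mol%), CO (10 bar), Et2NH, 90 °C
Reagents that add atoms: none
Why: PdCl2(dppf) is reduced in the flask to zerovalent palladium, which adds oxidatively to the C–I bond of 9; CO insertion gives an aroyl complex of divalent palladium, and amine-assisted transfer of alkyne 11 followed by reductive elimination forms C4a–C4 and C4–C3 in ynone 13. Diethylamine then adds in conjugate fashion to give enaminone 14, and the ortho phenol oxygen displaces the amine at the β-carbon by addition–elimination, forming O1–C2 and releasing diethylamine again. The closest known reaction type is the palladium-catalysed carbonylative Sonogashira coupling–cyclisation of 2-iodophenols with terminal alkynes under CO in a secondary amine, which gives flavones. Ring C closes in a net 6-endo-dig oxa-Michael mode and no stereocentre is formed. The step needs 6-endo closure instead of 5-exo closure (aurone) and carbonylative coupling instead of direct coupling (2-arylbenzofuran); the first is secured by passage through enaminone 14, in which only the β-carbon is electrophilic, and the second by CO pressure and the absence of a copper co-catalyst. In the substrate only the oxygen on the future C8a is free, its neighbour being a MOM ether, and the chelating bisphosphine is chosen because the iodide is flanked by the hydroxyl and a benzyloxy group.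

Step 9
Reactants: 15 5-(benzyloxy)-2-[4-(benzyloxy)phenyl]-7-methoxy-8-(methoxymethoxy)-4H-chromen-4-one
Product: 17 5-(benzyloxy)-2-[4-(benzyloxy)phenyl]-7-methoxy-4-oxo-4H-chromen-8-yl acetate, via 8-hydroxyflavone 16 (not isolated)
Conditions: conc. HCl (cat.), MeOH–THF, 45 °C; evaporate; then Ac2O, pyridine, DMAP (cat.), CH2Cl2, 0 °C → rt
Reagents that add atoms: acetic anhydride, CC(=O)OC(C)=O
Why: Acid-catalysed acetal exchange with methanol removes only the MOM group (aryl benzyl and methyl ethers are stable to dilute HCl), and DMAP-catalysed acylation then places the acetate on the single free hydroxyl, at C8, while every other oxygen is still capped.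

Step 10
Reactants: 17 5-(benzyloxy)-2-[4-(benzyloxy)phenyl]-7-methoxy-4-oxo-4H-chromen-8-yl acetate
Product: 19 5-(benzyloxy)-2-[4-(benzyloxy)phenyl]-3-hydroxy-7-methoxy-4-oxo-4H-chromen-8-yl acetate, via epoxide 18 (not isolated)
Conditions: DMDO (acetone solution), CH2Cl2, 0 °C → rt; evaporate; then p-TsOH·H2O (cat.), CH2Cl2, rt
Reagents that add atoms: dimethyldioxirane, CC1(C)OO1
Why: Epoxidation of the C2=C3 enol-ether double bond by the neutral dioxirane gives the cis-fused epoxide as a racemate whose two stereocentres are transient, and acid-catalysed opening at C2 through the O1-stabilised cation followed by loss of H3 isomerises it to the achiral 3-hydroxyflavone, the C5 oxygen being capped as this oxidation requires.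

Step 11
Reactants: 19 5-(benzyloxy)-2-[4-(benzyloxy)phenyl]-3-hydroxy-7-methoxy-4-oxo-4H-chromen-8-yl acetate
Product: 20 3,5-dihydroxy-2-(4-hydroxyphenyl)-7-methoxy-4-oxo-4H-chromen-8-yl acetate (pollenitin 8-acetate)
Conditions: H2 (1 atm), 10% Pd/C, EtOAc–THF, rt
Reagents that add atoms: none
Why: Catalytic hydrogenolysis cleaves both aryl benzyl ethers under neutral, non-nucleophilic conditions that leave the aryl acetate, the C7 methyl ether and the tetrasubstituted C2=C3 bond of the flavonol untouched.

**Compound list**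

1 | 2,4-dihydroxy-6-methoxybenzaldehyde | COc1cc(O)cc(O)c1C=O | starting material
2 | 4-(benzyloxy)-2-hydroxy-6-methoxybenzaldehyde | COc1cc(OCc2ccccc2)cc(O)c1C=O | intermediate
3 | 5-(benzyloxy)-2-formyl-3-methoxyphenyl diethylcarbamate | CCN(CC)C(=O)Oc1cc(OCc2ccccc2)cc(OC)c1C=O | intermediate
4 | 4-(benzyloxy)-2-[(diethylcarbamoyl)oxy]-6-methoxyphenyl formate | CCN(CC)C(=O)Oc1cc(OCc2ccccc2)cc(OC)c1OC=O | intermediate
5 | 5-(benzyloxy)-2-hydroxy-3-methoxyphenyl diethylcarbamate | CCN(CC)C(=O)Oc1cc(OCc2ccccc2)cc(OC)c1O | intermediate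
6 | 5-(benzyloxy)-3-methoxy-2-(methoxymethoxy)phenyl diethylcarbamate | CCN(CC)C(=O)Oc1cc(OCc2ccccc2)cc(OC)c1OCOC | intermediate
7 | {6-(benzyloxy)-2-[(diethylcarbamoyl)oxy]-4-methoxy-3-(methoxymethoxy)phenyl}lithium | CCN(CC)C(=O)Oc1c([Li])c(OCc2ccccc2)cc(OC)c1OCOC | intermediate
8 | 3-(benzyloxy)-2-iodo-5-methoxy-6-(methoxymethoxy)phenyl diethylcarbamate | CCN(CC)C(=O)Oc1c(I)c(OCc2ccccc2)cc(OC)c1OCOC | intermediate
9 | 3-(benzyloxy)-2-iodo-5-methoxy-6-(methoxymethoxy)phenol | Oc1c(I)c(OCc2ccccc2)cc(OC)c1OCOC | intermediate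
10 | 4-(benzyloxy)benzaldehyde | O=Cc1ccc(OCc2ccccc2)cc1 | starting material
11 | 1-(benzyloxy)-4-ethynylbenzene | C#Cc1ccc(OCc2ccccc2)cc1 | intermediate
12 | carbon monoxide | [C-]#[O+] | starting material
13 | 1-[6-(benzyloxy)-2-hydroxy-4-methoxy-3-(methoxymethoxy)phenyl]-3-[4-(benzyloxy)phenyl]prop-2-yn-1-one | COCOc1c(O)c(C(=O)C#Cc2ccc(OCc3ccccc3)cc2)c(OCc2ccccc2)cc1OC | intermediate
14 | (E)-1-[6-(benzyloxy)-2-hydroxy-4-methoxy-3-(methoxymethoxy)phenyl]-3-[4-(benzyloxy)phenyl]-3-(diethylamino)prop-2-en-1-one | CCN(CC)/C(=C/C(=O)c1c(O)c(OCOC)c(OC)cc1OCc1ccccc1)c1ccc(OCc2ccccc2)cc1 | intermediate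
15 | 5-(benzyloxy)-2-[4-(benzyloxy)phenyl]-7-methoxy-8-(methoxymethoxy)-4H-chromen-4-one | COc1cc(OCc2ccccc2)c2c(=O)cc(-c3ccc(OCc4ccccc4)cc3)oc2c1OCOC | intermediate
16 | 5-(benzyloxy)-2-[4-(benzyloxy)phenyl]-8-hydroxy-7-methoxy-4H-chromen-4-one | COc1cc(OCc2ccccc2)c2c(=O)cc(-c3ccc(OCc4ccccc4)cc3)oc2c1O | intermediate
17 | 5-(benzyloxy)-2-[4-(benzyloxy)phenyl]-7-methoxy-4-oxo-4H-chromen-8-yl acetate | COc1cc(OCc2ccccc2)c2c(=O)cc(-c3ccc(OCc4ccccc4)cc3)oc2c1OC(C)=O | intermediate
18 | 2,3-epoxide of 17 (flavone numbering; 2,3-epoxy-2,3-dihydro derivative, oxirane cis-fused to ring C, 2-aryl and 3-H on the face opposite to the oxirane oxygen; racemic, one enantiomer drawn) | O=C1[C@@H]2O[C@]2(c2ccc(OCc3ccccc3)cc2)Oc2c(OC(C)=O)c(OC)cc(OCc3ccccc3)c12 | intermediate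
19 | 5-(benzyloxy)-2-[4-(benzyloxy)phenyl]-3-hydroxy-7-methoxy-4-oxo-4H-chromen-8-yl acetate | COc1cc(OCc2ccccc2)c2c(=O)c(O)c(-c3ccc(OCc4ccccc4)cc3)oc2c1OC(C)=O | intermediate
20 | 3,5-dihydroxy-2-(4-hydroxyphenyl)-7-methoxy-4-oxo-4H-chromen-8-yl acetate (pollenitin 8-acetate; no stereocentre) | COc1cc(O)c2c(=O)c(O)c(-c3ccc(O)cc3)oc2c1OC(C)=O | target

**Step count and risks**

Total step count: 11 steps. Longest linear sequence: 10 steps (steps 1–6 and 8–11); step 7 is a one-step side branch.

Steps most likely to fail: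

1. Step 8. Oxidative addition may be slow at an iodide flanked by two oxygen substituents on an electron-rich ring. The aroylpalladium intermediate may be captured by diethylamine (amide formation), or CO-free coupling with 5-endo closure may lead toward a benzofuran. The fallback builds the ynone without palladium and sets out from 9. Capping the phenol with MOMCl and i-Pr2NEt would give 1-(benzyloxy)-2-iodo-5-methoxy-3,4-bis(methoxymethoxy)benzene F1. Iodine–lithium exchange (n-BuLi, THF, −78 °C) and formylation with DMF would give 6-(benzyloxy)-4-methoxy-2,3-bis(methoxymethoxy)benzaldehyde F2. Addition of the lithium acetylide of 11 (n-BuLi, THF, −78 °C) would give racemic 1-[6-(benzyloxy)-4-methoxy-2,3-bis(methoxymethoxy)phenyl]-3-[4-(benzyloxy)phenyl]prop-2-yn-1-ol F3. MnO2 in CH2Cl2 would oxidise it to 1-[6-(benzyloxy)-4-methoxy-2,3-bis(methoxymethoxy)phenyl]-3-[4-(benzyloxy)phenyl]prop-2-yn-1-one F4. HCl in MeOH would remove both MOM groups to give 1-[6-(benzyloxy)-2,3-dihydroxy-4-methoxyphenyl]-3-[4-(benzyloxy)phenyl]prop-2-yn-1-one F5, and Et2NH in EtOH should close this 6-endo through the enaminone. The fallback comes back to the route at 16, which is acetylated as in the second stage of step 9.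

2. Step 10. Epoxidation of the conjugated C2=C3 bond may be slow enough for the dioxirane to oxidise the benzylic C–H bonds of the two benzyl ethers, and opening of the epoxide may be diverted toward ring contraction instead of enolisation. The fallback hydroxylates C3 through the carbanion before the acetate is present and sets out from 15. C3 lithiation, borylation and oxidation (LDA, THF, −78 °C; B(OMe)3; H2O2, AcOH) would give 5-(benzyloxy)-2-[4-(benzyloxy)phenyl]-3-hydroxy-7-methoxy-8-(methoxymethoxy)-4H-chromen-4-one F6. Benzylation (BnBr, K2CO3, DMF) would give 3,5-bis(benzyloxy)-2-[4-(benzyloxy)phenyl]-7-methoxy-8-(methoxymethoxy)-4H-chromen-4-one F7. HCl in MeOH–THF would give 3,5-bis(benzyloxy)-2-[4-(benzyloxy)phenyl]-8-hydroxy-7-methoxy-4H-chromen-4-one F8, and Ac2O with pyridine would give 3,5-bis(benzyloxy)-2-[4-(benzyloxy)phenyl]-7-methoxy-4-oxo-4H-chromen-8-yl acetate F9. Hydrogenolysis under the conditions of step 11 would remove all three benzyl groups, so the fallback comes back to the route at 20.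

3. Step 6. Hydroxide attack may be sluggish at a carbamoyl group shielded by two ortho substituents, and prolonged heating in ethanolic base may cause reductive loss of iodine. The fallback replaces hydrolysis by hydride reduction and sets out from 8. Cp2Zr(H)Cl in THF at rt should add hydride to the carbamate carbonyl; collapse of the zirconium hemiaminal releases the aryloxide and aqueous work-up gives the phenol. No new compound arises (F0), and the fallback comes back to the route at 9.

**Further compounds**

F1 | step 8 | 1-(benzyloxy)-2-iodo-5-methoxy-3,4-bis(methoxymethoxy)benzene | COCOc1c(I)c(OCc2ccccc2)cc(OC)c1OCOC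
F2 | step 8 | 6-(benzyloxy)-4-methoxy-2,3-bis(methoxymethoxy)benzaldehyde | COCOc1c(C=O)c(OCc2ccccc2)cc(OC)c1OCOC
F3 | step 8 | 1-[6-(benzyloxy)-4-methoxy-2,3-bis(methoxymethoxy)phenyl]-3-[4-(benzyloxy)phenyl]prop-2-yn-1-ol (racemic) | COCOc1c(C(O)C#Cc2ccc(OCc3ccccc3)cc2)c(OCc2ccccc2)cc(OC)c1OCOC
F4 | step 8 | 1-[6-(benzyloxy)-4-methoxy-2,3-bis(methoxymethoxy)phenyl]-3-[4-(benzyloxy)phenyl]prop-2-yn-1-one | COCOc1c(C(=O)C#Cc2ccc(OCc3ccccc3)cc2)c(OCc2ccccc2)cc(OC)c1OCOC
F5 | step 8 | 1-[6-(benzyloxy)-2,3-dihydroxy-4-methoxyphenyl]-3-[4-(benzyloxy)phenyl]prop-2-yn-1-one | COc1cc(OCc2ccccc2)c(C(=O)C#Cc2ccc(OCc3ccccc3)cc2)c(O)c1O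
F6 | step 10 | 5-(benzyloxy)-2-[4-(benzyloxy)phenyl]-3-hydroxy-7-methoxy-8-(methoxymethoxy)-4H-chromen-4-one | COc1cc(OCc2ccccc2)c2c(=O)c(O)c(-c3ccc(OCc4ccccc4)cc3)oc2c1OCOC
F7 | step 10 | 3,5-bis(benzyloxy)-2-[4-(benzyloxy)phenyl]-7-methoxy-8-(methoxymethoxy)-4H-chromen-4-one | COc1cc(OCc2ccccc2)c2c(=O)c(OCc3ccccc3)c(-c3ccc(OCc4ccccc4)cc3)oc2c1OCOC
F8 | step 10 | 3,5-bis(benzyloxy)-2-[4-(benzyloxy)phenyl]-8-hydroxy-7-methoxy-4H-chromen-4-one | COc1cc(OCc2ccccc2)c2c(=O)c(OCc3ccccc3)c(-c3ccc(OCc4ccccc4)cc3)oc2c1O
F9 | step 10 | 3,5-bis(benzyloxy)-2-[4-(benzyloxy)phenyl]-7-methoxy-4-oxo-4H-chromen-8-yl acetate | COc1cc(OCc2ccccc2)c2c(=O)c(OCc3ccccc3)c(-c3ccc(OCc4ccccc4)cc3)oc2c1OC(C)=O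
F0 | step 6 | none | none
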